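(The numbers in the tables come from a simulation for an exercise.)

**The constants.** The constants are hidden, but this comparison needs one reading from the runs: how the monomer in chains, X, responds to c(D).

in all of them: L 0.050 M (fed, over 12 h)
- violet: D 0.046 mM; run made earlier
- grey: D 0.16 mM; run made earlier
- Wednesday's: D 0.23 mM; time 40 h
- Monday's: D 0.080 mM; time 40 h

| run | time / h | X / % |
|---|---|---|
| violet | 6.00 | 0 |
| violet | 12.0 | 3.4 |
| violet | 15.0 | 5.9 |
| violet | 25.0 | 13.1 |
| violet | 30.0 | 17.6 |
| grey | 2.50 | 0.7 |
| grey | 4.00 | 0.9 |
| grey | 8.00 | 2.4 |
| grey | 15.0 | 19.0 |
| grey | 30.0 | 40.9 |

(scatter of a reading: 1 percentage point)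

- the average divides the monomer in chains by the number of chains begun, living and dead together
- candidate steps: L -> E; L + J -> X + J; L + D -> J + X
- the earlier runs do not show the number of chains; that part of a forecast is a guess
- percentages count the whole charge, also what has not yet gone in

1. which of the two ends with the longer chains by the average number of monomer units in a chain (chains begun, living or dead) ("neither" if they lie within 10%) (Wednesday's / Monday's / neither)
2. average number of monomer units in a chain (chains begun, living or dead) at the end, Wednesday's
3. average number of monomer units in a chain (chains begun, living or dead) at the end, Monday's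

**Turned round.** We guess that each D begins one chain, so average length is X divided by c(D). For Wednesday's to end longer, with the same feed of L and the same time, its X must exceed Monday's by more than the c(D) factor of 2.88.

**Apparent order.** The logarithm of the X ratio over that of the c(D) ratio, grey against violet at 30.0 h, is 0.676; we call it the apparent order of X in D. With L and time held, length goes as c(D) to the power of this order minus one. The two therefore count as equal for orders from 0.910 to 1.09, and Wednesday's leads above that band. Our reading stands below the band. If it holds at the later time, Wednesday's X should be 2.04 times Monday's, and Monday's chains 1.41 times as long as Wednesday's. We commit to these ratios, not to absolute lengths.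

**The forecast.** It names Monday's, with 175 units for Wednesday's and 240 for Monday's, a ratio of 1.37. Among its grounds it says that “initiation is only partly complete”.

**The flask.** The winner is Monday's, at 193 units against 137 for Wednesday's.

    L → E (k = 1.80 × 10⁻⁴ min⁻¹)
    L + J → X + J, rate k2*[J]*[L] (k = 2.90 M⁻¹ min⁻¹)
    L + D → J + X (k = 0.280 M⁻¹ min⁻¹)

**Why Monday's.** Monday's chains are longer because of its smaller charge of D: with Wednesday's c(D), its 193 units become 137. Wednesday's X stood at 63.1% of the charge against Monday's 30.9%, a ratio of 2.04 beside our 2.04, and its free D was down to 0% of its own charge. Raising c(D) in Monday's flask to 3.2 × 10⁻⁴ M, the order predicts 123 units, and that flask gives 115.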